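**Plan**

- Retrosynthetic cuts, in order: the two silyl ethers; C15=C15′ of the polyene (Julia–Kocienski); the O1–C2 bond of the hexahydrobenzofuran (allenol cyclisation, the allene coming from an alkynyl epoxide); the alkyne–lactone C–C bond (Sonogashira); and the C4–C5 bond of the furan-2(5H)-one (ring-closing Heck).
- Enabling feature: in the lactone ring (O1, C2, C3, C4, C5) the O1–C5 bond is an enol-ester bond to a 1,3-diene. The ring therefore opens at C4–C5 to an acyclic dienyl (E)-2,3-dibromoacrylate in which C4 carries bromine cis to the ester and lies 1,5 to C5.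
- Forward order: butenolide ring (steps 1–4); ring-B ethynyl epoxide from actinol (5–11); union and dihydrofuran ring (12–14); sulfone (15–17); ring-A dienynal (18–20); chain union and desilylation (21–22).
- Stereochemistry: both carbinol centres from (4R,6R)-actinol; C7a of the benzofuran from Sharpless epoxidation; C2 of the benzofuran from anti-SN2′ hydride delivery followed by axis-to-centre transfer; alkene geometry from the (E)-enynol, thermodynamic control at the ylidene and at C15, and an E-selective Wittig step.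

Key step: step 4

Remark: propiolic acid, (E)-3-methylpent-2-en-4-yn-1-ol and (4R,6R)-actinol are taken as commercial; the target is read as the (5Z)-lactone with a (2R,6S,7aR)-hexahydrobenzofuranyl group and a (4R)-cyclohexenol.

**Route**

Step 1
Reactants: 1 propiolic acid
Product: 2 (2E)-2,3-dibromoprop-2-enoic acid
Conditions: Br2 (1.0 equiv), CHCl3, 0 °C to rt, dark
Reagents that add atoms: bromine (BrBr)
Why: Electrophilic bromination of the alkyne should proceed by anti addition to give the (E)-dibromide, which places the β-bromine cis to the carboxyl group as the later ring closure requires.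

Step 2
Reactants: 3 (2E)-3-methylpent-2-en-4-yn-1-ol
Product: 4 tert-butyldimethyl{[(2E)-3-methylpent-2-en-4-yn-1-yl]oxy}silane
Conditions: TBSCl, imidazole, DMF, 0 °C to rt
Reagents that add atoms: tert-butyldimethylsilyl chloride (CC(C)(C)[Si](C)(C)Cl)
Why: Standard silylation of a primary alcohol masks the allylic hydroxyl against acyl transfer and redox isomerisation in the next two steps.

Step 3
Reactants: 2 (2E)-2,3-dibromoprop-2-enoic acid; 4 tert-butyldimethyl{[(2E)-3-methylpent-2-en-4-yn-1-yl]oxy}silane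
Product: 5 (1Z,3E)-5-[(tert-butyldimethylsilyl)oxy]-3-methylpenta-1,3-dien-1-yl (2E)-2,3-dibromoprop-2-enoate
Conditions: Ru(η3-CH2C(CH3)CH2)2[Ph2P(CH2)4PPh2] (2 mol %), toluene, 50 °C
Reagents that add atoms: none
Why: Ruthenium-vinylidene-mediated anti-Markovnikov addition of a carboxylic acid to a terminal alkyne should put the carboxylate oxygen on the terminal carbon of the enyne and give the (1Z)-dienyl ester, leaving the vinyl bromides and the internal alkene untouched.

Step 4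
Reactants: 5 (1Z,3E)-5-[(tert-butyldimethylsilyl)oxy]-3-methylpenta-1,3-dien-1-yl (2E)-2,3-dibromoprop-2-enoate
Product: 7 (5Z)-3-bromo-5-[(2E)-4-[(tert-butyldimethylsilyl)oxy]-2-methylbut-2-en-1-ylidene]furan-2(5H)-one, via (5E)-ylidene isomer 6 (not isolated)
Conditions: Pd(OAc)2 (10 mol %), P(2-furyl)3 (20 mol %), Ag2CO3 (1.0 equiv), MeCN (0.01 M), 60 °C; then I2 (5 mol %), CH2Cl2, rt, daylight
Reagents that add atoms: none
Why: Proposed new method: an intramolecular Mizoroki–Heck reaction in which the alkene partner is the enol-ester double bond of the tether itself, the closest known type being 5-exo Heck cyclisations of vinyl halides onto tethered enol ethers and 1,3-dienes; oxidative addition of zerovalent palladium at the β-C–Br bond (the conjugate, more electron-poor position, as in selective couplings of 2,3-dibromopropenoates) is followed by syn carbopalladation of the O–CH=CH bond at the oxygen-bearing carbon and syn β-hydride elimination of the C5–H. The ring (O1, C2, C3, C4, C5) closes in the 5-exo-trig mode, which is secured because only this mode leaves palladium as an η3-allyl unit on the diene and because cationic palladium (Ag2CO3 removes bromide) prefers the oxygen-substituted alkene carbon. No sp3 stereocentre is formed; the only stereochemical element is the exocyclic C5=C bond, for which syn addition and syn elimination from the (1Z)-ester should give mainly the (5E)-isomer 6, and iodine-catalysed equilibration should then convert it into the thermodynamically preferred (5Z)-isomer 7, in which the diene chain avoids the C4–H. The selectivities needed are β- over α-C–Br insertion, cyclisation over intermolecular coupling (high dilution, the minor s-cis ester rotamer being the reactive one) and loss of the C5–H in preference to an allylic C–H of the silyloxymethyl group, the last favoured by the acidity of the γ-hydrogen and by full conjugation with the lactone. The α-bromine is retained as the handle for step 12.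

Step 5
Reactants: 8 (4R,6R)-4-hydroxy-2,2,6-trimethylcyclohexan-1-one (actinol)
Product: 9 (4R,6R)-4-[(tert-butyldimethylsilyl)oxy]-2,2,6-trimethylcyclohexan-1-one
Conditions: TBSCl, imidazole, DMF, rt
Reagents that add atoms: tert-butyldimethylsilyl chloride (CC(C)(C)[Si](C)(C)Cl)
Why: Silylation of the secondary alcohol protects the chiral-pool carbinol, which becomes both ring carbinol centres of the target, without touching either stereocentre.

Step 6
Reactants: 9 (4R,6R)-4-[(tert-butyldimethylsilyl)oxy]-2,2,6-trimethylcyclohexan-1-one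
Product: 10 (4R)-4-[(tert-butyldimethylsilyl)oxy]-2,6,6-trimethylcyclohex-1-en-1-yl trifluoromethanesulfonate
Conditions: LiN(iPr)2, THF, −78 °C; PhNTf2, −78 °C to rt
Reagents that add atoms: N-phenylbis(trifluoromethanesulfonimide) (O=S(=O)(N(c1ccccc1)S(=O)(=O)C(F)(F)F)C(F)(F)F)
Why: The ketone has a single enolisable position, so O-triflation of its lithium enolate should give the tetrasubstituted enol triflate, erasing the methyl-bearing stereocentre on purpose and leaving the carbinol centre intact.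

Step 7
Reactants: 10 (4R)-4-[(tert-butyldimethylsilyl)oxy]-2,6,6-trimethylcyclohex-1-en-1-yl trifluoromethanesulfonate
Product: 11 methyl (4R)-4-[(tert-butyldimethylsilyl)oxy]-2,6,6-trimethylcyclohex-1-ene-1-carboxylate
Conditions: Pd(OAc)2 (5 mol %), PPh3 (10 mol %), CO (1 atm), MeOH, Et3N, DMF, 60 °C
Reagents that add atoms: carbon monoxide ([C-]#[O+]); methanol (CO)
Why: Palladium-catalysed alkoxycarbonylation of an enol triflate (oxidative addition, CO insertion, methanolysis) should give the conjugated ester.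

Step 8
Reactants: 11 methyl (4R)-4-[(tert-butyldimethylsilyl)oxy]-2,6,6-trimethylcyclohex-1-ene-1-carboxylate
Product: 12 [(4R)-4-[(tert-butyldimethylsilyl)oxy]-2,6,6-trimethylcyclohex-1-en-1-yl]methanol
Conditions: iBu2AlH (2.5 equiv), CH2Cl2, −78 °C; Rochelle salt work-up
Reagents that add atoms: none
Why: 1,2-Reduction of the conjugated ester with an aluminium hydride should give the allylic alcohol needed for directed epoxidation.

Step 9
Reactants: 12 [(4R)-4-[(tert-butyldimethylsilyl)oxy]-2,6,6-trimethylcyclohex-1-en-1-yl]methanol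
Product: 13 [(1R,4S,6R)-4-[(tert-butyldimethylsilyl)oxy]-2,2,6-trimethyl-7-oxabicyclo[4.1.0]heptan-1-yl]methanol (epoxide anti to the silyloxy group)
Conditions: Ti(OiPr)4 (20 mol %), D-(−)-diethyl tartrate (24 mol %), tBuOOH, 4 Å MS, CH2Cl2, −20 °C
Reagents that add atoms: tert-butyl hydroperoxide (CC(C)(C)OO)
Why: Sharpless asymmetric epoxidation under reagent control by D-(−)-tartrate should deliver oxygen to the alkene face anti to the silyloxy group, setting both epoxide carbons and with them the later C7a (R) centre of the furanoid.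

Step 10
Reactants: 13 [(1R,4S,6R)-4-[(tert-butyldimethylsilyl)oxy]-2,2,6-trimethyl-7-oxabicyclo[4.1.0]heptan-1-yl]methanol
Product: 14 (1S,4S,6R)-4-[(tert-butyldimethylsilyl)oxy]-2,2,6-trimethyl-7-oxabicyclo[4.1.0]heptane-1-carbaldehyde
Conditions: Pr4N[RuO4] (5 mol %), N-methylmorpholine N-oxide, 4 Å MS, CH2Cl2, rt
Reagents that add atoms: none
Why: Ley–Griffith oxidation should convert the hindered primary alcohol into the non-enolisable epoxy aldehyde under neutral conditions that leave the epoxide intact (the descriptor at C1 changes by priority only).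

Step 11
Reactants: 14 (1S,4S,6R)-4-[(tert-butyldimethylsilyl)oxy]-2,2,6-trimethyl-7-oxabicyclo[4.1.0]heptane-1-carbaldehyde
Product: 15 (1R,4S,6R)-4-[(tert-butyldimethylsilyl)oxy]-1-ethynyl-2,2,6-trimethyl-7-oxabicyclo[4.1.0]heptane
Conditions: dimethyl (1-diazo-2-oxopropyl)phosphonate, K2CO3, MeOH, 0 °C to rt
Reagents that add atoms: dimethyl (1-diazo-2-oxopropyl)phosphonate (COP(=O)(OC)C(=[N+]=[N-])C(C)=O)
Why: Seyferth–Gilbert homologation in its Ohira–Bestmann form should turn the aldehyde, which has no α-hydrogen to epimerise, into the terminal alkyne under mild carbonate conditions.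

Step 12
Reactants: 7 (5Z)-3-bromo-5-[(2E)-4-[(tert-butyldimethylsilyl)oxy]-2-methylbut-2-en-1-ylidene]furan-2(5H)-one; 15 (1R,4S,6R)-4-[(tert-butyldimethylsilyl)oxy]-1-ethynyl-2,2,6-trimethyl-7-oxabicyclo[4.1.0]heptane
Product: 16 (5Z)-3-{[(1R,4S,6R)-4-[(tert-butyldimethylsilyl)oxy]-2,2,6-trimethyl-7-oxabicyclo[4.1.0]heptan-1-yl]ethynyl}-5-[(2E)-4-[(tert-butyldimethylsilyl)oxy]-2-methylbut-2-en-1-ylidene]furan-2(5H)-one
Conditions: PdCl2(PPh3)2 (5 mol %), CuI (10 mol %), Et3N, THF, 0 °C to rt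
Reagents that add atoms: none
Why: Sonogashira coupling at the activated α-bromo-enoate should be fast enough at room temperature that oxidative addition to the vinyl bromide outpaces SN2′ attack of zerovalent palladium on the propargylic epoxide.

Step 13
Reactants: 16 (5Z)-3-{[(1R,4S,6R)-4-[(tert-butyldimethylsilyl)oxy]-2,2,6-trimethyl-7-oxabicyclo[4.1.0]heptan-1-yl]ethynyl}-5-[(2E)-4-[(tert-butyldimethylsilyl)oxy]-2-methylbut-2-en-1-ylidene]furan-2(5H)-one
Product: 17 (5Z)-3-{(Sa)-2-[(2R,4S)-4-[(tert-butyldimethylsilyl)oxy]-2-hydroxy-2,6,6-trimethylcyclohexylidene]ethenyl}-5-[(2E)-4-[(tert-butyldimethylsilyl)oxy]-2-methylbut-2-en-1-ylidene]furan-2(5H)-one (allenic hydrogen on the face of the carbinol methyl group)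
Conditions: Pd2(dba)3·CHCl3 (2.5 mol %), PBu3 (10 mol %), HCO2H/Et3N (1.5 equiv each), THF, rt
Reagents that add atoms: none
Why: Palladium-catalysed formate hydrogenolysis of an alkynyl epoxide should proceed by anti-SN2′ oxidative addition to an allenylpalladium alkoxide, formate decarboxylation and reductive elimination with retention, so hydrogen enters anti to the departing C–O bond, which fixes the allene axis and frees the tertiary alcohol with its configuration retained.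

Step 14
Reactants: 17 (5Z)-3-{(Sa)-2-[(2R,4S)-4-[(tert-butyldimethylsilyl)oxy]-2-hydroxy-2,6,6-trimethylcyclohexylidene]ethenyl}-5-[(2E)-4-[(tert-butyldimethylsilyl)oxy]-2-methylbut-2-en-1-ylidene]furan-2(5H)-one
Product: 18 (5Z)-3-[(2R,6S,7aR)-6-[(tert-butyldimethylsilyl)oxy]-4,4,7a-trimethyl-2,4,5,6,7,7a-hexahydro-1-benzofuran-2-yl]-5-[(2E)-4-[(tert-butyldimethylsilyl)oxy]-2-methylbut-2-en-1-ylidene]furan-2(5H)-one
Conditions: AgNO3 (20 mol %), CaCO3, acetone/H2O, rt, dark
Reagents that add atoms: none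
Why: Silver-catalysed 5-endo-trig cycloisomerisation of an α-hydroxyallene (anti oxymetalation, protodemetalation) should close the 2,5-dihydrofuran with axis-to-centre chirality transfer, placing the C2 hydrogen cis to the C7a methyl group (2R).

Step 15
Reactants: 18 (5Z)-3-[(2R,6S,7aR)-6-[(tert-butyldimethylsilyl)oxy]-4,4,7a-trimethyl-2,4,5,6,7,7a-hexahydro-1-benzofuran-2-yl]-5-[(2E)-4-[(tert-butyldimethylsilyl)oxy]-2-methylbut-2-en-1-ylidene]furan-2(5H)-one
Product: 19 (5Z)-3-[(2R,6S,7aR)-6-[(tert-butyldimethylsilyl)oxy]-4,4,7a-trimethyl-2,4,5,6,7,7a-hexahydro-1-benzofuran-2-yl]-5-[(2E)-4-hydroxy-2-methylbut-2-en-1-ylidene]furan-2(5H)-one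
Conditions: HF·pyridine, pyridine, THF, 0 °C
Reagents that add atoms: none
Why: Buffered fluoride should cleave the unhindered primary allylic silyl ether much faster than the hindered secondary ring silyl ether, and the excess pyridine keeps the medium too weakly acidic to ionise the dihydrofuran C2–O bond.

Step 16
Reactants: 19 (5Z)-3-[(2R,6S,7aR)-6-[(tert-butyldimethylsilyl)oxy]-4,4,7a-trimethyl-2,4,5,6,7,7a-hexahydro-1-benzofuran-2-yl]-5-[(2E)-4-hydroxy-2-methylbut-2-en-1-ylidene]furan-2(5H)-one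
Product: 20 (5Z)-5-[(2E)-4-(1,3-benzothiazol-2-ylsulfanyl)-2-methylbut-2-en-1-ylidene]-3-[(2R,6S,7aR)-6-[(tert-butyldimethylsilyl)oxy]-4,4,7a-trimethyl-2,4,5,6,7,7a-hexahydro-1-benzofuran-2-yl]furan-2(5H)-one
Conditions: 2-mercaptobenzothiazole, PPh3, DIAD, THF, 0 °C
Reagents that add atoms: 2-mercaptobenzothiazole (Sc1nc2ccccc2s1)
Why: Mitsunobu thioetherification should displace the activated primary allylic alcohol by SN2 at the unhindered terminus under neutral conditions.

Step 17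
Reactants: 20 (5Z)-5-[(2E)-4-(1,3-benzothiazol-2-ylsulfanyl)-2-methylbut-2-en-1-ylidene]-3-[(2R,6S,7aR)-6-[(tert-butyldimethylsilyl)oxy]-4,4,7a-trimethyl-2,4,5,6,7,7a-hexahydro-1-benzofuran-2-yl]furan-2(5H)-one
Product: 21 (5Z)-5-[(2E)-4-(1,3-benzothiazol-2-ylsulfonyl)-2-methylbut-2-en-1-ylidene]-3-[(2R,6S,7aR)-6-[(tert-butyldimethylsilyl)oxy]-4,4,7a-trimethyl-2,4,5,6,7,7a-hexahydro-1-benzofuran-2-yl]furan-2(5H)-one
Conditions: (NH4)6Mo7O24·4H2O (10 mol %), 30% H2O2, EtOH, 0 °C to rt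
Reagents that add atoms: hydrogen peroxide (OO)
Why: Molybdate-catalysed peroxide oxidation should be selective for sulfur at low temperature and take the sulfide to the sulfone without epoxidising the conjugated or ring alkenes.

Step 18
Reactants: 10 (4R)-4-[(tert-butyldimethylsilyl)oxy]-2,6,6-trimethylcyclohex-1-en-1-yl trifluoromethanesulfonate; 3 (2E)-3-methylpent-2-en-4-yn-1-ol
Product: 22 (2E)-5-[(4R)-4-[(tert-butyldimethylsilyl)oxy]-2,6,6-trimethylcyclohex-1-en-1-yl]-3-methylpent-2-en-4-yn-1-ol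
Conditions: Pd(PPh3)4 (5 mol %), CuI (10 mol %), Et3N, DMF, 50 °C
Reagents that add atoms: none
Why: Sonogashira coupling of the enol triflate with the terminal enyne should install the ring–alkyne bond with the (E)-trisubstituted alkene of the enynol carried through unchanged.

Step 19
Reactants: 22 (2E)-5-[(4R)-4-[(tert-butyldimethylsilyl)oxy]-2,6,6-trimethylcyclohex-1-en-1-yl]-3-methylpent-2-en-4-yn-1-ol
Product: 23 (2E)-5-[(4R)-4-[(tert-butyldimethylsilyl)oxy]-2,6,6-trimethylcyclohex-1-en-1-yl]-3-methylpent-2-en-4-ynal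
Conditions: MnO2 (excess), CH2Cl2, rt
Reagents that add atoms: none
Why: Manganese dioxide oxidises the allylic alcohol selectively to the enal without isomerising the double bond.

Step 20
Reactants: 23 (2E)-5-[(4R)-4-[(tert-butyldimethylsilyl)oxy]-2,6,6-trimethylcyclohex-1-en-1-yl]-3-methylpent-2-en-4-ynal
Product: 24 (2E,4E)-7-[(4R)-4-[(tert-butyldimethylsilyl)oxy]-2,6,6-trimethylcyclohex-1-en-1-yl]-5-methylhepta-2,4-dien-6-ynal
Conditions: Ph3P=CHCHO, toluene, 70 °C
Reagents that add atoms: (triphenylphosphoranylidene)acetaldehyde (O=CC=P(c1ccccc1)(c1ccccc1)c1ccccc1)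
Why: Wittig reaction with the stabilised formyl ylide should add two carbons with E selectivity and stop at the less electrophilic dienal.

Step 21
Reactants: 21 (5Z)-5-[(2E)-4-(1,3-benzothiazol-2-ylsulfonyl)-2-methylbut-2-en-1-ylidene]-3-[(2R,6S,7aR)-6-[(tert-butyldimethylsilyl)oxy]-4,4,7a-trimethyl-2,4,5,6,7,7a-hexahydro-1-benzofuran-2-yl]furan-2(5H)-one; 24 (2E,4E)-7-[(4R)-4-[(tert-butyldimethylsilyl)oxy]-2,6,6-trimethylcyclohex-1-en-1-yl]-5-methylhepta-2,4-dien-6-ynal
Product: 26 bis(tert-butyldimethylsilyl) ether of the target (all-E chain; 5Z lactone), via (15Z)-isomer 25 (not isolated)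
Conditions: NaN(SiMe3)2, THF, −78 °C; then I2 (2 mol %), benzene, rt, diffuse light
Reagents that add atoms: none
Why: Julia–Kocienski olefination (addition of the allylic sulfonyl carbanion to the enal, Smiles rearrangement, loss of SO2 and benzothiazolone) should form the central disubstituted double bond mainly as the cis isomer 25, which iodine-catalysed equilibration should convert into the all-trans polyene 26 while the already thermodynamic (5Z)-ylidene is unaffected.

Step 22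
Reactants: 26 bis(tert-butyldimethylsilyl) ether of the target
Product: 27 (5Z)-3-[(2R,6S,7aR)-6-hydroxy-4,4,7a-trimethyl-2,4,5,6,7,7a-hexahydro-1-benzofuran-2-yl]-5-[(2E,4E,6E,8E)-11-[(4R)-4-hydroxy-2,6,6-trimethylcyclohex-1-en-1-yl]-2,9-dimethylundeca-2,4,6,8-tetraen-10-yn-1-ylidene]furan-2(5H)-one (target)
Conditions: Bu4NF/AcOH (1:1), THF, 0 °C to rt, dark
Reagents that add atoms: none
Why: Acetic-acid-buffered fluoride should remove both secondary silyl ethers under near-neutral conditions, avoiding acid-induced epimerisation at the dihydrofuran C2 and base-induced opening of the ylidene lactone.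

**Compound list**

1 | propiolic acid | C#CC(=O)O | starting material
2 | (2E)-2,3-dibromoprop-2-enoic acid | OC(=O)/C(Br)=C\Br | intermediate
3 | (2E)-3-methylpent-2-en-4-yn-1-ol | C#C/C(C)=C/CO | starting material
4 | tert-butyldimethyl{[(2E)-3-methylpent-2-en-4-yn-1-yl]oxy}silane | C#C/C(C)=C/CO[Si](C)(C)C(C)(C)C | intermediate
5 | (1Z,3E)-5-[(tert-butyldimethylsilyl)oxy]-3-methylpenta-1,3-dien-1-yl (2E)-2,3-dibromoprop-2-enoate | Br/C=C(/Br)C(=O)O/C=C\C(C)=C\CO[Si](C)(C)C(C)(C)C | intermediate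
6 | (5E)-3-bromo-5-[(2E)-4-[(tert-butyldimethylsilyl)oxy]-2-methylbut-2-en-1-ylidene]furan-2(5H)-one | CC(C)(C)[Si](C)(C)OC/C=C(C)/C=C1\C=C(Br)C(=O)O1 | intermediate (not isolated)
7 | (5Z)-3-bromo-5-[(2E)-4-[(tert-butyldimethylsilyl)oxy]-2-methylbut-2-en-1-ylidene]furan-2(5H)-one | CC(C)(C)[Si](C)(C)OC/C=C(C)/C=C1/C=C(Br)C(=O)O1 | intermediate
8 | (4R,6R)-4-hydroxy-2,2,6-trimethylcyclohexan-1-one (actinol) | C[C@H]1C(=O)C(C)(C)C[C@H](O)C1 | starting material
9 | (4R,6R)-4-[(tert-butyldimethylsilyl)oxy]-2,2,6-trimethylcyclohexan-1-one | C[C@H]1C(=O)C(C)(C)C[C@H](O[Si](C)(C)C(C)(C)C)C1 | intermediate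
10 | (4R)-4-[(tert-butyldimethylsilyl)oxy]-2,6,6-trimethylcyclohex-1-en-1-yl trifluoromethanesulfonate | CC1=C(OS(=O)(=O)C(F)(F)F)C(C)(C)C[C@H](O[Si](C)(C)C(C)(C)C)C1 | intermediate
11 | methyl (4R)-4-[(tert-butyldimethylsilyl)oxy]-2,6,6-trimethylcyclohex-1-ene-1-carboxylate | CC1=C(C(=O)OC)C(C)(C)C[C@H](O[Si](C)(C)C(C)(C)C)C1 | intermediate
12 | [(4R)-4-[(tert-butyldimethylsilyl)oxy]-2,6,6-trimethylcyclohex-1-en-1-yl]methanol | CC1=C(CO)C(C)(C)C[C@H](O[Si](C)(C)C(C)(C)C)C1 | intermediate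
13 | [(1R,4S,6R)-4-[(tert-butyldimethylsilyl)oxy]-2,2,6-trimethyl-7-oxabicyclo[4.1.0]heptan-1-yl]methanol | OC[C@]12C(C)(C)C[C@H](O[Si](C)(C)C(C)(C)C)C[C@@]1(C)O2 | intermediate
14 | (1S,4S,6R)-4-[(tert-butyldimethylsilyl)oxy]-2,2,6-trimethyl-7-oxabicyclo[4.1.0]heptane-1-carbaldehyde | O=C[C@]12C(C)(C)C[C@H](O[Si](C)(C)C(C)(C)C)C[C@@]1(C)O2 | intermediate
15 | (1R,4S,6R)-4-[(tert-butyldimethylsilyl)oxy]-1-ethynyl-2,2,6-trimethyl-7-oxabicyclo[4.1.0]heptane | C#C[C@]12C(C)(C)C[C@H](O[Si](C)(C)C(C)(C)C)C[C@@]1(C)O2 | intermediate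
16 | (5Z)-3-{[(1R,4S,6R)-4-[(tert-butyldimethylsilyl)oxy]-2,2,6-trimethyl-7-oxabicyclo[4.1.0]heptan-1-yl]ethynyl}-5-[(2E)-4-[(tert-butyldimethylsilyl)oxy]-2-methylbut-2-en-1-ylidene]furan-2(5H)-one | CC(C)(C)[Si](C)(C)OC/C=C(C)/C=C1/C=C(C#C[C@]23C(C)(C)C[C@H](O[Si](C)(C)C(C)(C)C)C[C@@]2(C)O3)C(=O)O1 | intermediate
17 | (5Z)-3-{(Sa)-2-[(2R,4S)-4-[(tert-butyldimethylsilyl)oxy]-2-hydroxy-2,6,6-trimethylcyclohexylidene]ethenyl}-5-[(2E)-4-[(tert-butyldimethylsilyl)oxy]-2-methylbut-2-en-1-ylidene]furan-2(5H)-one | CC(C)(C)[Si](C)(C)OC/C=C(C)/C=C1/C=C(C=[C@]=C2C(C)(C)C[C@H](O[Si](C)(C)C(C)(C)C)C[C@@]2(C)O)C(=O)O1 | intermediate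
18 | (5Z)-3-[(2R,6S,7aR)-6-[(tert-butyldimethylsilyl)oxy]-4,4,7a-trimethyl-2,4,5,6,7,7a-hexahydro-1-benzofuran-2-yl]-5-[(2E)-4-[(tert-butyldimethylsilyl)oxy]-2-methylbut-2-en-1-ylidene]furan-2(5H)-one | CC(C)(C)[Si](C)(C)OC/C=C(C)/C=C1/C=C([C@H]2C=C3C(C)(C)C[C@H](O[Si](C)(C)C(C)(C)C)C[C@@]3(C)O2)C(=O)O1 | intermediate
19 | (5Z)-3-[(2R,6S,7aR)-6-[(tert-butyldimethylsilyl)oxy]-4,4,7a-trimethyl-2,4,5,6,7,7a-hexahydro-1-benzofuran-2-yl]-5-[(2E)-4-hydroxy-2-methylbut-2-en-1-ylidene]furan-2(5H)-one | OC/C=C(C)/C=C1/C=C([C@H]2C=C3C(C)(C)C[C@H](O[Si](C)(C)C(C)(C)C)C[C@@]3(C)O2)C(=O)O1 | intermediate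
20 | (5Z)-5-[(2E)-4-(1,3-benzothiazol-2-ylsulfanyl)-2-methylbut-2-en-1-ylidene]-3-[(2R,6S,7aR)-6-[(tert-butyldimethylsilyl)oxy]-4,4,7a-trimethyl-2,4,5,6,7,7a-hexahydro-1-benzofuran-2-yl]furan-2(5H)-one | C(/C=C(C)/C=C1/C=C([C@H]2C=C3C(C)(C)C[C@H](O[Si](C)(C)C(C)(C)C)C[C@@]3(C)O2)C(=O)O1)Sc1nc2ccccc2s1 | intermediate
21 | (5Z)-5-[(2E)-4-(1,3-benzothiazol-2-ylsulfonyl)-2-methylbut-2-en-1-ylidene]-3-[(2R,6S,7aR)-6-[(tert-butyldimethylsilyl)oxy]-4,4,7a-trimethyl-2,4,5,6,7,7a-hexahydro-1-benzofuran-2-yl]furan-2(5H)-one | O=S(=O)(C/C=C(C)/C=C1/C=C([C@H]2C=C3C(C)(C)C[C@H](O[Si](C)(C)C(C)(C)C)C[C@@]3(C)O2)C(=O)O1)c1nc2ccccc2s1 | intermediate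
22 | (2E)-5-[(4R)-4-[(tert-butyldimethylsilyl)oxy]-2,6,6-trimethylcyclohex-1-en-1-yl]-3-methylpent-2-en-4-yn-1-ol | CC1=C(C#C/C(C)=C/CO)C(C)(C)C[C@H](O[Si](C)(C)C(C)(C)C)C1 | intermediate
23 | (2E)-5-[(4R)-4-[(tert-butyldimethylsilyl)oxy]-2,6,6-trimethylcyclohex-1-en-1-yl]-3-methylpent-2-en-4-ynal | CC1=C(C#C/C(C)=C/C=O)C(C)(C)C[C@H](O[Si](C)(C)C(C)(C)C)C1 | intermediate
24 | (2E,4E)-7-[(4R)-4-[(tert-butyldimethylsilyl)oxy]-2,6,6-trimethylcyclohex-1-en-1-yl]-5-methylhepta-2,4-dien-6-ynal | CC1=C(C#C/C(C)=C/C=C/C=O)C(C)(C)C[C@H](O[Si](C)(C)C(C)(C)C)C1 | intermediate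
25 | (15Z)-isomer of 26 (central disubstituted double bond cis; all else as in 26) | CC1=C(C#C/C(C)=C/C=C/C=C\C=C(C)\C=C2\C=C([C@H]3C=C4C(C)(C)C[C@H](O[Si](C)(C)C(C)(C)C)C[C@@]4(C)O3)C(=O)O2)C(C)(C)C[C@H](O[Si](C)(C)C(C)(C)C)C1 | intermediate (not isolated)
26 | (5Z)-3-[(2R,6S,7aR)-6-[(tert-butyldimethylsilyl)oxy]-4,4,7a-trimethyl-2,4,5,6,7,7a-hexahydro-1-benzofuran-2-yl]-5-[(2E,4E,6E,8E)-11-[(4R)-4-[(tert-butyldimethylsilyl)oxy]-2,6,6-trimethylcyclohex-1-en-1-yl]-2,9-dimethylundeca-2,4,6,8-tetraen-10-yn-1-ylidene]furan-2(5H)-one | CC1=C(C#C/C(C)=C/C=C/C=C/C=C(C)/C=C2/C=C([C@H]3C=C4C(C)(C)C[C@H](O[Si](C)(C)C(C)(C)C)C[C@@]4(C)O3)C(=O)O2)C(C)(C)C[C@H](O[Si](C)(C)C(C)(C)C)C1 | intermediate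
27 | (5Z)-3-[(2R,6S,7aR)-6-hydroxy-4,4,7a-trimethyl-2,4,5,6,7,7a-hexahydro-1-benzofuran-2-yl]-5-[(2E,4E,6E,8E)-11-[(4R)-4-hydroxy-2,6,6-trimethylcyclohex-1-en-1-yl]-2,9-dimethylundeca-2,4,6,8-tetraen-10-yn-1-ylidene]furan-2(5H)-one | CC1=C(C#C/C(C)=C/C=C/C=C/C=C(C)/C=C2/C=C([C@H]3C=C4C(C)(C)C[C@H](O)C[C@@]4(C)O3)C(=O)O2)C(C)(C)C[C@H](O)C1 | target

**Step count and risks**

Total step count: 22. Longest linear sequence: 15 steps (5–17, 21, 22, from actinol 8).

Steps most likely to fail: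

1. Step 4 (proposed new method). The vinylpalladium intermediate may lose the α-bromine by β-halide elimination, or couple intermolecularly, before the ester reaches the s-cis rotamer needed for ring closure; β-hydride elimination may also go towards the silyloxymethyl end. The fallback forms the O1–C5 bond last instead of the C4–C5 bond and uses known chemistry. It sets out from 2 and 4: Sonogashira coupling at the β-bromide (PdCl2(PPh3)2, CuI, Et3N, MeCN, rt) should give (2E,6E)-2-bromo-8-[(tert-butyldimethylsilyl)oxy]-6-methylocta-2,6-dien-4-ynoic acid F1, which should lactonise in the same flask by 5-exo-dig anti addition of the carboxylate across the alkyne. It comes back to the route at 7.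

2. Step 13. Hydride may be delivered to the propargylic instead of the allenic position, the conjugated lactone may suffer reduction, or the allenol may cyclise under palladium with erosion of the axis-to-centre transfer. The fallback replaces the allene by the epoxide-to-furanoid rearrangement. It sets out from 15 and 7: hydroboration of 15 (pinacolborane, catalytic dicyclohexylborane, rt) should give 2-[(E)-2-[(1S,4S,6R)-4-[(tert-butyldimethylsilyl)oxy]-2,2,6-trimethyl-7-oxabicyclo[4.1.0]heptan-1-yl]ethenyl]-4,4,5,5-tetramethyl-1,3,2-dioxaborolane F2. Suzuki–Miyaura coupling with 7 (Pd(PPh3)4, K3PO4, THF/H2O, rt) should give (5Z)-3-{(E)-2-[(1S,4S,6R)-4-[(tert-butyldimethylsilyl)oxy]-2,2,6-trimethyl-7-oxabicyclo[4.1.0]heptan-1-yl]ethenyl}-5-[(2E)-4-[(tert-butyldimethylsilyl)oxy]-2-methylbut-2-en-1-ylidene]furan-2(5H)-one F3. Acid-catalysed rearrangement (pyridinium p-toluenesulfonate, CH2Cl2, rt) should open the epoxide at the allylic carbon and close the dihydrofuran with retention at C7a, giving 18 together with its C2 epimer, (5Z)-3-[(2S,6S,7aR)-6-[(tert-butyldimethylsilyl)oxy]-4,4,7a-trimethyl-2,4,5,6,7,7a-hexahydro-1-benzofuran-2-yl]-5-[(2E)-4-[(tert-butyldimethylsilyl)oxy]-2-methylbut-2-en-1-ylidene]furan-2(5H)-one F4, to be removed by chromatography. It comes back to the route at 18.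

3. Step 21. The sulfonyl carbanion is vinylogous to the lactone and may degrade or self-condense, and equilibration of the central double bond may stay incomplete. The fallback moves the carbanion to the robust ring-A half and forms the neighbouring double bond by an E-selective Horner–Wadsworth–Emmons reaction. It sets out from 19 and 22. Oxidation of 19 (MnO2, CH2Cl2) should give (2E)-4-[(2Z)-4-[(2R,6S,7aR)-6-[(tert-butyldimethylsilyl)oxy]-4,4,7a-trimethyl-2,4,5,6,7,7a-hexahydro-1-benzofuran-2-yl]-5-oxofuran-2(5H)-ylidene]-3-methylbut-2-enal F5, and Wittig homologation with Ph3P=CHCHO should give (2E,4E)-6-[(2Z)-4-[(2R,6S,7aR)-6-[(tert-butyldimethylsilyl)oxy]-4,4,7a-trimethyl-2,4,5,6,7,7a-hexahydro-1-benzofuran-2-yl]-5-oxofuran-2(5H)-ylidene]-5-methylhexa-2,4-dienal F6. Appel bromination of 22 (CBr4, PPh3) should give {[(1R)-4-[(3E)-5-bromo-3-methylpent-3-en-1-yn-1-yl]-3,5,5-trimethylcyclohex-3-en-1-yl]oxy}(tert-butyl)dimethylsilane F7, and Michaelis–Arbuzov reaction with P(OEt)3 (100 °C) should give diethyl [(2E)-5-[(4R)-4-[(tert-butyldimethylsilyl)oxy]-2,6,6-trimethylcyclohex-1-en-1-yl]-3-methylpent-2-en-4-yn-1-yl]phosphonate F8. Deprotonation of F8 (LiN(SiMe3)2, THF, −78 °C) and addition of F6 should give the protected polyene. It comes back to the route at 26.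

**Further compounds**

F1 | step 4 | (2E,6E)-2-bromo-8-[(tert-butyldimethylsilyl)oxy]-6-methylocta-2,6-dien-4-ynoic acid | OC(=O)/C(Br)=C\C#C/C(C)=C/CO[Si](C)(C)C(C)(C)C
F2 | step 13 | 2-[(E)-2-[(1S,4S,6R)-4-[(tert-butyldimethylsilyl)oxy]-2,2,6-trimethyl-7-oxabicyclo[4.1.0]heptan-1-yl]ethenyl]-4,4,5,5-tetramethyl-1,3,2-dioxaborolane | CC1(C)OB(/C=C/[C@]23C(C)(C)C[C@H](O[Si](C)(C)C(C)(C)C)C[C@@]2(C)O3)OC1(C)C
F3 | step 13 | (5Z)-3-{(E)-2-[(1S,4S,6R)-4-[(tert-butyldimethylsilyl)oxy]-2,2,6-trimethyl-7-oxabicyclo[4.1.0]heptan-1-yl]ethenyl}-5-[(2E)-4-[(tert-butyldimethylsilyl)oxy]-2-methylbut-2-en-1-ylidene]furan-2(5H)-one | CC(C)(C)[Si](C)(C)OC/C=C(C)/C=C1/C=C(/C=C/[C@]23C(C)(C)C[C@H](O[Si](C)(C)C(C)(C)C)C[C@@]2(C)O3)C(=O)O1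
F4 | step 13 | (5Z)-3-[(2S,6S,7aR)-6-[(tert-butyldimethylsilyl)oxy]-4,4,7a-trimethyl-2,4,5,6,7,7a-hexahydro-1-benzofuran-2-yl]-5-[(2E)-4-[(tert-butyldimethylsilyl)oxy]-2-methylbut-2-en-1-ylidene]furan-2(5H)-one | CC(C)(C)[Si](C)(C)OC/C=C(C)/C=C1/C=C([C@@H]2C=C3C(C)(C)C[C@H](O[Si](C)(C)C(C)(C)C)C[C@@]3(C)O2)C(=O)O1
F5 | step 21 | (2E)-4-[(2Z)-4-[(2R,6S,7aR)-6-[(tert-butyldimethylsilyl)oxy]-4,4,7a-trimethyl-2,4,5,6,7,7a-hexahydro-1-benzofuran-2-yl]-5-oxofuran-2(5H)-ylidene]-3-methylbut-2-enal | O=C/C=C(C)/C=C1/C=C([C@H]2C=C3C(C)(C)C[C@H](O[Si](C)(C)C(C)(C)C)C[C@@]3(C)O2)C(=O)O1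
F6 | step 21 | (2E,4E)-6-[(2Z)-4-[(2R,6S,7aR)-6-[(tert-butyldimethylsilyl)oxy]-4,4,7a-trimethyl-2,4,5,6,7,7a-hexahydro-1-benzofuran-2-yl]-5-oxofuran-2(5H)-ylidene]-5-methylhexa-2,4-dienal | O=C/C=C/C=C(C)/C=C1/C=C([C@H]2C=C3C(C)(C)C[C@H](O[Si](C)(C)C(C)(C)C)C[C@@]3(C)O2)C(=O)O1
F7 | step 21 | {[(1R)-4-[(3E)-5-bromo-3-methylpent-3-en-1-yn-1-yl]-3,5,5-trimethylcyclohex-3-en-1-yl]oxy}(tert-butyl)dimethylsilane | CC1=C(C#C/C(C)=C/CBr)C(C)(C)C[C@H](O[Si](C)(C)C(C)(C)C)C1
F8 | step 21 | diethyl [(2E)-5-[(4R)-4-[(tert-butyldimethylsilyl)oxy]-2,6,6-trimethylcyclohex-1-en-1-yl]-3-methylpent-2-en-4-yn-1-yl]phosphonate | CC1=C(C#C/C(C)=C/CP(=O)(OCC)OCC)C(C)(C)C[C@H](O[Si](C)(C)C(C)(C)C)C1
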